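**Retrosynthetic overview**
- The target is the bis-phenol released from its 8,3'-di-O-acetate by ester methanolysis.
- The pyranone ring is formed last, by a new dehydrogenative C(aryl)–H/O–H ring closure (O1–C8a bond) of a symmetric 1,3-diaryl-1,3-diketone.
- Rings A and B are the same 3-oxy-4,5-dimethoxybenzoyl unit, so the diketone comes from C-acylation of the aryl methyl ketone with the matching aroyl chloride.
- The ketone is made from that same aroyl chloride (acyl Negishi coupling), which comes from 3-hydroxy-4,5-dimethoxybenzoic acid by O-acetylation and chlorination.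
- Ring order: both benzene rings are bought intact; only the central pyranone ring is built (step 5).

Assumption: the target is achiral (no stereocentre, no stereogenic axis), so "single enantiomer" is taken to mean the single constitutional isomer drawn; no numbered compound carries a stereocentre.

**Step 1**
Reactants: 1 3-hydroxy-4,5-dimethoxybenzoic acid
Product: 2 3-acetoxy-4,5-dimethoxybenzoic acid
Conditions: Ac2O (4 equiv), H2SO4 (cat.), 60 °C, 1 h; pour into ice-water, filter
Reagents that add atoms: acetic anhydride, CC(=O)OC(C)=O
Why: Acid-catalysed O-acetylation of a phenol with acetic anhydride (aspirin-type esterification) is selective for the phenolic OH because any mixed anhydride at the carboxyl group is hydrolysed in the water quench, and acetyl is chosen because the weakly donating OAc group later steers the key ring closure.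

**Step 2**
Reactants: 2 3-acetoxy-4,5-dimethoxybenzoic acid
Product: 3 3-acetoxy-4,5-dimethoxybenzoyl chloride
Conditions: (COCl)2 (1.3 equiv), DMF (cat.), CH2Cl2, 0 °C → rt; evaporate (one portion goes to step 3, the rest to step 4)
Reagents that add atoms: oxalyl chloride, O=C(Cl)C(=O)Cl
Why: Vilsmeier-type (DMF-catalysed) conversion of a carboxylic acid into its acid chloride with oxalyl chloride runs under neutral, anhydrous conditions that leave aryl acetates and methyl ethers untouched.

**Step 3**
Reactants: 3 3-acetoxy-4,5-dimethoxybenzoyl chloride
Product: 4 5-acetyl-2,3-dimethoxyphenyl acetate (3'-acetoxy-4',5'-dimethoxyacetophenone)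
Conditions: MeZnCl (1.2 equiv, 2 M in THF), Pd(PPh3)4 (3 mol %), THF, 0 °C → rt
Reagents that add atoms: methylzinc chloride, C[Zn]Cl
Why: Negishi acyl cross-coupling, in which Pd(0) inserts into the C(acyl)–Cl bond and transmetalation with the methylzinc reagent gives the methyl ketone without over-addition, since organozinc halides attack neither the aryl acetate nor the product ketone.

**Step 4**
Reactants: 4 5-acetyl-2,3-dimethoxyphenyl acetate; 3 3-acetoxy-4,5-dimethoxybenzoyl chloride
Product: 5 1,3-bis(3-acetoxy-4,5-dimethoxyphenyl)propane-1,3-dione (symmetric; mainly the chelated enol tautomer)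
Conditions: MgBr2·OEt2 (2.5 equiv), i-Pr2NEt (3 equiv), CH2Cl2, rt, 2 h; 1 M HCl work-up
Reagents that add atoms: none
Why: Soft-enolisation crossed Claisen-type C-acylation, in which MgBr2 activates ketone 4 so that the amine base forms the magnesium enolate, which is C-acylated by acid chloride 3 and then held as the unreactive magnesium diketonate, all without a strong or nucleophilic base that would cleave the aryl acetates.

**Step 5**
Reactants: 5 1,3-bis(3-acetoxy-4,5-dimethoxyphenyl)propane-1,3-dione
Product: 6 8-acetoxy-2-(3-acetoxy-4,5-dimethoxyphenyl)-6,7-dimethoxy-4H-chromen-4-one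
Conditions: 3,6-di-tert-butyl-9-mesityl-10-phenylacridinium BF4 (5 mol %), Co(dmgH)2(py)Cl (5 mol %), HFIP/DCE 1:3 (0.02 M), 450 nm LEDs, Ar, rt, 24 h
Reagents that add atoms: none
Why: Proposed new method: an acceptorless dehydrogenative C(aryl)–H/O–H cyclisation of a 1,3-diaryl-1,3-diketone to a flavone, which to my knowledge has not been described; the excited acridinium (E* about +2.0 V vs SCE) oxidises one dimethoxyaryl ring of 5 to its radical cation, the oxygen of the adjacent enolised diketone adds intramolecularly (six-membered ring) at C2, the site para to the coplanar 5-OMe donor and ortho to the weakly donating OAc (the alternative C6 is only ortho to OMe, para to OAc and shielded by the in-plane OMe methyl), and the resulting cyclohexadienyl radical is oxidised and deprotonated by the cobaloxime, which releases H2 and returns the acridine radical to the acridinium; because 5 is symmetric it does not matter which ring is oxidised, and the acetates both block phenol oxidation and supply the electronic bias between C2 and C6; the closest known reaction types are acridinium-photocatalysed site-selective nucleophilic C–H functionalisation of alkoxyarenes via arene radical cations (para to OMe), acridinium/cobaloxime dehydrogenative lactonisation of 2-arylbenzoic acids, and oxidant-mediated C–O ring closure of α-aryl ketones to benzofurans.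

**Step 6**
Reactants: 6 8-acetoxy-2-(3-acetoxy-4,5-dimethoxyphenyl)-6,7-dimethoxy-4H-chromen-4-one
Product: 7 8-hydroxy-2-(3-hydroxy-4,5-dimethoxyphenyl)-6,7-dimethoxy-4H-chromen-4-one (CNP0264497.0)
Conditions: HCl (1.25 M in MeOH), 40 °C, 6 h
Reagents that add atoms: none
Why: Acid-catalysed transesterification (methanolysis) of the two aryl acetates releases both phenols as methyl acetate, under conditions to which the flavone core and the four methyl ethers are inert.

**Compound list**
1 | 3-hydroxy-4,5-dimethoxybenzoic acid | COc1cc(C(=O)O)cc(O)c1OC | starting material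
2 | 3-acetoxy-4,5-dimethoxybenzoic acid | COc1cc(C(=O)O)cc(OC(C)=O)c1OC | intermediate
3 | 3-acetoxy-4,5-dimethoxybenzoyl chloride | COc1cc(C(=O)Cl)cc(OC(C)=O)c1OC | intermediate
4 | 5-acetyl-2,3-dimethoxyphenyl acetate | COc1cc(C(C)=O)cc(OC(C)=O)c1OC | intermediate
5 | 1,3-bis(3-acetoxy-4,5-dimethoxyphenyl)propane-1,3-dione | COc1cc(C(=O)CC(=O)c2cc(OC)c(OC)c(OC(C)=O)c2)cc(OC(C)=O)c1OC | intermediate
6 | 8-acetoxy-2-(3-acetoxy-4,5-dimethoxyphenyl)-6,7-dimethoxy-4H-chromen-4-one | COc1cc(-c2cc(=O)c3cc(OC)c(OC)c(OC(C)=O)c3o2)cc(OC(C)=O)c1OC | intermediate
7 | 8-hydroxy-2-(3-hydroxy-4,5-dimethoxyphenyl)-6,7-dimethoxy-4H-chromen-4-one | COc1cc(-c2cc(=O)c3cc(OC)c(OC)c(O)c3o2)cc(O)c1OC | target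

**Step count and risk**
Total steps: 6. Longest linear sequence: 6 (1 → 2 → 3 → 4 → 5 → 6 → 7; compound 3 is used in both step 3 and step 4).

Three steps most likely to fail:

Step 5 (the proposed new ring closure). The risks are closure at C6 instead of C2, giving the 6-acetoxy-7,8-dimethoxy isomer, oxidation of the enol leading to C–C dimers, and low conversion. The fallback uses known chemistry only; it sets out from 4 and comes back to the route at 6. Ketone 4 is ring-brominated with NBS in MeCN at rt, an electrophilic aromatic substitution para to the 5-OMe group, to give 1-(3-acetoxy-2-bromo-4,5-dimethoxyphenyl)ethanone F1. F1 is C-acylated with acid chloride 3 under the step 4 conditions (MgBr2·OEt2, i-Pr2NEt, CH2Cl2) to give 1-(3-acetoxy-2-bromo-4,5-dimethoxyphenyl)-3-(3-acetoxy-4,5-dimethoxyphenyl)propane-1,3-dione F2. The pyranone ring is then closed by the established copper-catalysed intramolecular Ullmann-type O-arylation of 1-(2-bromoaryl)-1,3-diketones (CuI 10 mol %, 1,10-phenanthroline 20 mol %, anhydrous K3PO4, toluene, 100 °C), which gives 6. Here the position of the ring oxygen is fixed by the bromine and not by the electronics of a radical cation.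

Step 4 (C-acylation to the diketone). The risks are O-acylation, a second acylation to the triketone, and acetyl transfer from an aryl acetate. The fallback replaces the acylation by an aldol addition followed by oxidation; it sets out from 3 and comes back at 5. Acid chloride 3 is reduced by Rosenmund hydrogenolysis (H2, Pd/BaSO4, 2,6-lutidine, toluene) to 3-acetoxy-4,5-dimethoxybenzaldehyde F3. The boron enolate of ketone 4 (Bu2BOTf, i-Pr2NEt, CH2Cl2, –78 °C, non-oxidative work-up) adds to F3 to give racemic 1,3-bis(3-acetoxy-4,5-dimethoxyphenyl)-3-hydroxypropan-1-one F4. Its single stereocentre is removed when Dess–Martin periodinane (CH2Cl2, rt) oxidises the β-hydroxy ketone to diketone 5.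

Step 3 (acyl Negishi coupling). The risks are attack on the aryl acetate, reduction or decarbonylation at palladium, and incomplete coupling. The fallback installs the methyl ketone before the acetate by organolithium addition to a carboxylate; it sets out from 1 and comes back at 4. Acid 1 is treated with MeLi (3.5 equiv, THF, 0 °C → rt, then aqueous HCl), the classical ketone synthesis from a lithium carboxylate, to give 1-(3-hydroxy-4,5-dimethoxyphenyl)ethanone F5. Acetylation of F5 (Ac2O, pyridine, rt) gives 4.

**Further compounds**
F1 | step 5 | 1-(3-acetoxy-2-bromo-4,5-dimethoxyphenyl)ethanone | COc1cc(C(C)=O)c(Br)c(OC(C)=O)c1OC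
F2 | step 5 | 1-(3-acetoxy-2-bromo-4,5-dimethoxyphenyl)-3-(3-acetoxy-4,5-dimethoxyphenyl)propane-1,3-dione | COc1cc(C(=O)CC(=O)c2cc(OC)c(OC)c(OC(C)=O)c2Br)cc(OC(C)=O)c1OC
F3 | step 4 | 3-acetoxy-4,5-dimethoxybenzaldehyde | COc1cc(C=O)cc(OC(C)=O)c1OC
F4 | step 4 | 1,3-bis(3-acetoxy-4,5-dimethoxyphenyl)-3-hydroxypropan-1-one (racemic) | COc1cc(C(O)CC(=O)c2cc(OC)c(OC)c(OC(C)=O)c2)cc(OC(C)=O)c1OC
F5 | step 3 | 1-(3-hydroxy-4,5-dimethoxyphenyl)ethanone | COc1cc(C(C)=O)cc(O)c1OC
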